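I began from a ratio. Let u be the fraction of substrate left, and ρ the rate of its loss to self-condensation divided by the rate of its loss into the chain, both taken at u = 1. The first loss goes as u squared and, as I took it, the second as u, so substrate consumed at u becomes target with the share s = 1/(1 + ρu), the selectivity factor of these flasks.

common to all: initiator 15 mM

| charge | substrate | partner | protic impurity | remark | time |
|---|---|---|---|---|---|
| south-east | 0.16 M | 0.32 M | 0.016 M | run made earlier |  |
| south-west | 0.16 M | 0.32 M | 0.0080 M | run made earlier |  |
| north-east | 0.16 M | 0.32 M | 0.012 M | run made earlier |  |
| noon | 0.16 M | 0.320 M (fed, over 1.60 h) | 0.0160 M | all but partner at the start; partner goes in evenly over 1.60 h, the run ends at 2.0 h | 2.0 h |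
| spring | 0.16 M | 0.320 M | 0.0160 M | everything together in a closed stirred flask, run for 2.0 h | 2.0 h |
| midnight | 0.16 M | 0.320 M | 0.0160 M | one stirred flow tank at steady state, fed with the mixture as stated, mean residence time 2.0 h |  |
| autumn | 0.16 M (fed, over 1.60 h) | 0.320 M | 0.0160 M | a stirred flask in which substrate is dosed at a steady rate over 1.60 h without added volume, worked up at 2.0 h | 2.0 h |

| south-east: time / min | south-east: target / % | south-west: time / min | south-west: target / % | north-east: time / min | north-east: target / % |
|---|---|---|---|---|---|
| 30.0 | 43.1 | 25.0 | 41.4 | 8.00 | 21.8 |
| 60.0 | 47.7 | 50.0 | 46.9 | 20.0 | 37.5 |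
| 90.0 | 47.4 | 80.0 | 48.3 | 40.0 | 45.4 |
| 120 | 47.7 | 90.0 | 48.4 | 90.0 | 48.9 |

(each reading ± 1 percentage point)

- a species is counted by the substrate in it: one ended chains B or self-condensation product counts as two
- the stated concentrations are those of everything mixed, before any reaction; amounts are the same in each set-up
- what may be going on: 2 first chain carrier -> ended chains B; partner + first chain carrier -> target + second chain carrier; initiator -> 2 initiating radical; 2 substrate -> self-condensation product; partner + protic impurity -> quenched reagent; substrate + initiating radical -> capped initiator + first chain carrier; 2 second chain carrier -> ended chains A; substrate + second chain carrier -> by-product + first chain carrier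
- the feed brings no volume worth counting
- the earlier runs were made in a closed, stirred flask

1. order of the set-ups by the amount of target at the outlet or at the end, in percent of the substrate put in, highest first (noon / spring / midnight / autumn)
2. amount of target at the outlet or at the end, in percent of the substrate put in, noon
3. amount of target at the outlet or at the end, in percent of the substrate put in, spring
4. amount of target at the outlet or at the end, in percent of the substrate put in, midnight
5. amount of target at the outlet or at the end, in percent of the substrate put in, autumn

Integrating s over u in a closed flask gives a final yield of ln(1 + ρ)/ρ. The late readings stand at 48.1 %, with protic impurity from 0.0080 M to 0.016 M, and this plateau read as ρ gives 2.76, the ratio of the two losses at full charge.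

In slow motion, a closed flask starts at s = 26.6 %, so self-condensation takes more than the chain. The shares become equal in the middle of the run, at u = 0.362, and from then on the chain leads, but that fraction of the charge is what remains for it to win. The north-east reading at 20.0 min gives, by the same integration, u = 0.121 and a chain constant a = 0.0536 min⁻¹.

Spring repeats the south-east recipe, so I kept 48.1 %. The midnight tank balances feed against both losses at u = 0.107, which gives me 68.9 %. Autumn's dosing holds u near 0.140, which gives me 72.1 %. Noon keeps u high while partner is still thin, which the rule does not cover, so I put it below the plateau without a figure.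

The forecast, with a ratio of 2.6 against my 2.76, ordered them autumn > midnight > spring > noon. It gave noon 35 % (23 % to 46 %), spring 47.8 % (46.5 % to 49.2 %), midnight 65 % (52 % to 73 %) and autumn 72 % (60 % to 81 %), holding that “the low steady substrate level favours the chain”.

The flasks came out as autumn > midnight > spring > noon: noon 25.4 %, spring 48.8 %, midnight 73.5 %, autumn 77.7 %.

    2 first chain carrier → ended chains B (k = 2.00 × 10⁷ M⁻¹ s⁻¹)
    partner + first chain carrier → target + second chain carrier (k = 2.30 × 10⁷ M⁻¹ h⁻¹)
    initiator → 2 initiating radical (k = 0.0160 h⁻¹)
    2 substrate → self-condensation product (k = 24.0 M⁻¹ h⁻¹)
    partner + protic impurity → quenched reagent (k = 13.0 M⁻¹ h⁻¹)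
    substrate + initiating radical → capped initiator + first chain carrier (k = 87000 M⁻¹ s⁻¹)
    2 second chain carrier → ended chains A (k = 9.00 × 10⁸ M⁻¹ s⁻¹)
    substrate + second chain carrier → by-product + first chain carrier (k = 1.20 × 10⁵ M⁻¹ s⁻¹)

Midnight left 10.3 % of its substrate at the outlet, and with that u the share rule gives 69.8 % against the 73.5 % found. Noon's partner is fed, so ρ gives it no yield by the closed-flask integration, but its 25.4 % can be held against the share 26.6 % that ρ gives a closed flask at the start, and it is lower than that share. The neighbouring flask is noon with partner raised to 0.80 M, or 5.00 equiv. It ended with 0 % of its substrate and 92 % of its partner left, and its 31.6 % of target is more than that same starting share but less than the closed-flask plateau of 48.1 %.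

All runs are simulated on assumed constants.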